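Numbering each ring from the butyryl carbon (C1) through C2–OH, C3–CH2 bridge, C4–OH and C5–CH3 to C6–OCH3, the shared CH2 sits on C3, flanked by the oxygen-bearing C2 and C4 in both rings. That is the substitution pattern left when a vinylketene is annulated onto an ynol ether, so both benzene rings are cut at C2–C3 and C4–C5 and traced to one skipped bis(siloxyalkyne), TIPSO–C≡C–CH2–C≡C–OTIPS, and two molecules of 3-methoxy-2-methylcyclobutenone. A single thermal operation should build both arenes with CH3 and OCH3 already in place, leaving C1 as the only free ring carbon, where the butyryl groups are then delivered from the C2 oxygen.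

Key step: step 5

Assumption: penta-1,4-diyne 3 is too volatile and too easily isomerised to be stored neat, so it is carried as an assayed THF solution; 1-ethoxyprop-1-yne is taken as a purchasable reagent.

Remark on the chemistry: atom mapping of the annulation puts the free hydroxyl on C2 (from the cyclobutenone carbonyl) and the silyl ether on C4 (from the ynol ether oxygen), and the structures of both annulation partners and of their product follow from this mapping. Because the target is a symmetrical dimer, the cyclobutenone in step 5 and the acid chloride in step 6 are each used in at least two equivalents, one per ring. Step 5 is run in base-washed glassware with a hindered pyridine, because ynol ethers do not tolerate traces of acid.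

Step 1
Reactants: 1 propargyl bromide (3-bromoprop-1-yne); 2 ethynylmagnesium bromide
Product: 3 penta-1,4-diyne
Conditions: CuCl (cat.), THF, 0 → 40 °C; cold aq. NH4Cl; codistilled with THF, assayed by 1H NMR
Reagents that add atoms: none
Why: Copper-catalysed SN2 coupling of an alkynyl Grignard reagent with a propargylic halide is the standard preparation of skipped diynes, and it needs no strong base that would isomerise the product to the conjugated diyne.

Step 2
Reactants: 3 penta-1,4-diyne
Product: 6 1,5-bis(triisopropylsilyloxy)penta-1,4-diyne, via dilithium diacetylide 4 (not isolated), via dilithium bis(ynolate) 5 (not isolated)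
Conditions: n-BuLi (2.05 equiv), THF, −78 °C; t-BuOOLi (2.1 equiv, from t-BuOOH and LiN(SiMe3)2, THF, −78 °C), −78 → 0 °C; i-Pr3SiOTf (2.2 equiv), −78 °C; hexane/aq. NaHCO3
Reagents that add atoms: tert-butyl hydroperoxide CC(C)(C)OO; triisopropylsilyl trifluoromethanesulfonate CC(C)[Si](C(C)C)(C(C)C)OS(=O)(=O)C(F)(F)F
Why: The acetylenic protons are the most acidic and are removed at −78 °C before the central CH2, each lithium acetylide is then oxidised at carbon by oxygen transfer from lithium tert-butylperoxide to a lithium ynolate (electrophilic oxidation of a carbanion), and the bulky silyl triflate traps the ambident ynolate on oxygen, which is the known route to triisopropylsilyl ynol ethers.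

Step 3
Reactants: 7 1-ethoxyprop-1-yne; 8 acetyl chloride
Product: 10 3-ethoxy-2-methylcyclobut-2-en-1-one, via ketene 9 (not isolated)
Conditions: Et3N, MeCN, 23 °C, slow addition of 8
Reagents that add atoms: none
Why: Ketene released by dehydrochlorination is intercepted in a [2+2] cycloaddition by the electron-rich ynol ether, whose methyl-bearing carbon attacks the ketene carbonyl carbon, which fixes CH3 at C2 and OEt at C3 of the cyclobutenone.

Step 4
Reactants: 10 3-ethoxy-2-methylcyclobut-2-en-1-one
Product: 11 3-methoxy-2-methylcyclobut-2-en-1-one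
Conditions: anhydrous MeOH (solvent), camphorsulfonic acid (cat.), 23 °C; evaporate and repeat once; solid NaHCO3
Reagents that add atoms: methanol CO
Why: Acid-catalysed addition–elimination at the β-carbon of the vinylogous ester (transetherification) swaps OEt for OMe, the equilibrium being pulled over by methanol as solvent and by removal of ethanol on evaporation.

Step 5
Reactants: 6 1,5-bis(triisopropylsilyloxy)penta-1,4-diyne; 11 3-methoxy-2-methylcyclobut-2-en-1-one (2.4 equiv)
Product: 16 2,2'-methylenebis[5-methoxy-4-methyl-3-(triisopropylsilyloxy)phenol], via vinylketene 12 (not isolated), via bis(vinylcyclobutenone) 13 (not isolated), via bis(dienylketene) 14 (not isolated), via bis(cyclohexadienone) 15 (not isolated)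
Conditions: PhMe (degassed, 0.1 M), 2,6-di-tert-butyl-4-methylpyridine (0.2 equiv), base-washed sealed tube, argon, 80 → 110 °C
Reagents that add atoms: none
Why: Proposed new method: heating opens each cyclobutenone 11 by 4π electrocyclic ring opening to vinylketene 12, which adds across one ynol ether in a [2+2] sense (ketene carbonyl carbon to the CH2-bearing alkyne carbon, ketene α-carbon to the siloxy carbon) to give the 4-vinylcyclobutenones of 13, and a second 4π opening gives the dienylketenes of 14. Each benzene ring is then closed by thermal 6π electrocyclisation of a dienylketene (bond C1–C2), and tautomerisation of dienone 15 releases the C2 phenol. The closest known reaction is the Danheiser benzannulation of a single siloxyalkyne with a 3-alkyl- or 3-aryl-cyclobutenone to a resorcinol mono(silyl ether); new here are its twofold use on a skipped bis(ynol ether) and a vinylogous-ester cyclobutenone as the ketene source. No stereocentre persists, since the quaternary carbons of 13 are transient and are erased on aromatisation. The only selectivity required is the orientation of the ketene–alkyne addition, and it is secured by the polarisation of the ynol ether, whose bridge-side carbon is the nucleophilic terminus and therefore bonds to the electrophilic ketene carbon, placing the CH2 bridge between the two oxygenated carbons. Because the cascade runs under neutral thermal conditions, the central CH2 group, doubly propargylic at the start and doubly benzylic at the end, is left alone.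

Step 6
Reactants: 16 2,2'-methylenebis[5-methoxy-4-methyl-3-(triisopropylsilyloxy)phenol]; 17 butanoyl chloride (2.4 equiv)
Product: 18 methylenebis[5-methoxy-4-methyl-3-(triisopropylsilyloxy)-2,1-phenylene] dibutanoate
Conditions: 17 (2.4 equiv), Et3N (3 equiv), DMAP (cat.), CH2Cl2, 0 → 23 °C
Reagents that add atoms: none
Why: DMAP-catalysed O-acylation (nucleophilic acyl transfer) with two equivalents of the acid chloride esterifies both free phenols, one on each ring and the only nucleophilic heteroatoms left, while the hindered aryl silyl ethers are inert.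

Step 7
Reactants: 18 methylenebis[5-methoxy-4-methyl-3-(triisopropylsilyloxy)-2,1-phenylene] dibutanoate
Product: 19 1,1'-{methylenebis[2-hydroxy-6-methoxy-5-methyl-4-(triisopropylsilyloxy)-3,1-phenylene]}dibutan-1-one
Conditions: TiCl4 (2.5 equiv per ester), CH2Cl2, −20 → 23 °C; cold 1 M HCl
Reagents that add atoms: none
Why: Lewis acid-promoted Fries rearrangement moves each acyl group from the C2 oxygen to C1, the only unsubstituted ring carbon and one activated by the ortho phenoxide, the ortho methoxy and the para siloxy group, and the product is held as a six-membered titanium chelate that resists further reaction; any silyl ether lost here would only anticipate step 8.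

Step 8
Reactants: 19 1,1'-{methylenebis[2-hydroxy-6-methoxy-5-methyl-4-(triisopropylsilyloxy)-3,1-phenylene]}dibutan-1-one
Product: 20 pseudoaspidin
Conditions: Bu4NF (2.4 equiv), AcOH (2.4 equiv), THF, 0 °C
Reagents that add atoms: none
Why: Fluoride-induced Si–O cleavage (desilylation) frees the two C4 hydroxyls, and the acetic acid buffer keeps the medium from becoming basic enough to scramble the methylene bridge or to oxidise the phloroglucinol rings.

Compound list
1 | propargyl bromide (3-bromoprop-1-yne) | C#CCBr | starting material
2 | ethynylmagnesium bromide | C#C[Mg]Br | starting material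
3 | penta-1,4-diyne | C#CCC#C | intermediate
4 | dilithium penta-1,4-diyne-1,5-diide | [Li]C#CCC#C[Li] | intermediate (not isolated)
5 | dilithium penta-1,4-diyne-1,5-bis(olate) | [Li]OC#CCC#CO[Li] | intermediate (not isolated)
6 | 1,5-bis(triisopropylsilyloxy)penta-1,4-diyne | CC(C)[Si](C(C)C)(C(C)C)OC#CCC#CO[Si](C(C)C)(C(C)C)C(C)C | intermediate
7 | 1-ethoxyprop-1-yne | CCOC#CC | starting material
8 | acetyl chloride | CC(=O)Cl | starting material
9 | ketene (ethenone) | C=C=O | intermediate (not isolated)
10 | 3-ethoxy-2-methylcyclobut-2-en-1-one | CCOC1=C(C)C(=O)C1 | intermediate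
11 | 3-methoxy-2-methylcyclobut-2-en-1-one | COC1=C(C)C(=O)C1 | intermediate
12 | 3-methoxy-2-methylbuta-1,3-dien-1-one | O=C=C(C)C(OC)=C | intermediate (not isolated)
13 | 2,2'-methylenebis[4-(1-methoxyethenyl)-4-methyl-3-(triisopropylsilyloxy)cyclobut-2-en-1-one], both diastereomers, quaternary carbons transient | O=C1C(CC2=C(O[Si](C(C)C)(C(C)C)C(C)C)C(C)(C(OC)=C)C2=O)=C(O[Si](C(C)C)(C(C)C)C(C)C)C1(C)C(OC)=C | intermediate (not isolated)
14 | 2,2'-methylenebis[(3E)-5-methoxy-4-methyl-3-(triisopropylsilyloxy)hexa-1,3,5-trien-1-one] | O=C=C(CC(=C=O)/C(O[Si](C(C)C)(C(C)C)C(C)C)=C(C)\C(OC)=C)/C(O[Si](C(C)C)(C(C)C)C(C)C)=C(C)\C(OC)=C | intermediate (not isolated)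
15 | 2,2'-methylenebis[5-methoxy-4-methyl-3-(triisopropylsilyloxy)cyclohexa-2,4-dien-1-one] | O=C1CC(OC)=C(C)C(O[Si](C(C)C)(C(C)C)C(C)C)=C1CC1=C(O[Si](C(C)C)(C(C)C)C(C)C)C(C)=C(OC)CC1=O | intermediate (not isolated)
16 | 2,2'-methylenebis[5-methoxy-4-methyl-3-(triisopropylsilyloxy)phenol] | COc1cc(O)c(Cc2c(O)cc(OC)c(C)c2O[Si](C(C)C)(C(C)C)C(C)C)c(O[Si](C(C)C)(C(C)C)C(C)C)c1C | intermediate
17 | butanoyl chloride | CCCC(=O)Cl | starting material
18 | methylenebis[5-methoxy-4-methyl-3-(triisopropylsilyloxy)-2,1-phenylene] dibutanoate | CCCC(=O)Oc1cc(OC)c(C)c(O[Si](C(C)C)(C(C)C)C(C)C)c1Cc1c(OC(=O)CCC)cc(OC)c(C)c1O[Si](C(C)C)(C(C)C)C(C)C | intermediate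
19 | 1,1'-{methylenebis[2-hydroxy-6-methoxy-5-methyl-4-(triisopropylsilyloxy)-3,1-phenylene]}dibutan-1-one | CCCC(=O)c1c(O)c(Cc2c(O)c(C(=O)CCC)c(OC)c(C)c2O[Si](C(C)C)(C(C)C)C(C)C)c(O[Si](C(C)C)(C(C)C)C(C)C)c(C)c1OC | intermediate
20 | pseudoaspidin, 1,1'-[methylenebis(2,4-dihydroxy-6-methoxy-5-methyl-3,1-phenylene)]dibutan-1-one | CCCC(=O)c1c(O)c(Cc2c(O)c(C)c(OC)c(C(=O)CCC)c2O)c(O)c(C)c1OC | target

Total step count: 8. Longest linear sequence: 6 steps (1 → 2 → 5 → 6 → 7 → 8, or 3 → 4 → 5 → 6 → 7 → 8).

Steps most likely to fail

1. Step 5 (twofold benzannulation).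
- Ring opening of the vinylogous-ester cyclobutenone may be slow enough that the ynol ether termini decay first by thermal silyl migration to silylketenes.
- The phenol formed in the first annulation may add across the neighbouring ynol ether in a six-membered hydroalkoxylation, or be O-acylated by vinylketene, before the second ring is built.
- Fallback, known chemistry only, giving up the annulation for the classical acylate-then-bridge order: it sets out from butanoyl chloride 17 and comes back to the route at the target 20. Friedel–Crafts acylation of commercial 2-methylbenzene-1,3,5-triol with 17 (1 equiv, AlCl3, PhNO2) should give 1-(2,4,6-trihydroxy-3-methylphenyl)butan-1-one F1. Dibenzylation (BnBr, 2 equiv, K2CO3, acetone) is expected to spare the most hindered and most strongly chelated hydroxyl, the one between acyl and methyl, giving 1-[4,6-bis(benzyloxy)-2-hydroxy-3-methylphenyl]butan-1-one F2. O-Methylation (MeI, K2CO3, DMF) gives 1-[4,6-bis(benzyloxy)-2-methoxy-3-methylphenyl]butan-1-one F3, and hydrogenolysis (H2, Pd/C, EtOAc) gives 1-(4,6-dihydroxy-2-methoxy-3-methylphenyl)butan-1-one F4, whose single free ring carbon lies between the two hydroxyls. Condensation of two molecules of F4 with one of formaldehyde (aq. CH2O, aq. KOH, 0 → 23 °C, then acidification) installs the methylene bridge and gives 20.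

2. Step 2 (twofold acetylide oxidation and silylation).
- The dilithium diacetylide may aggregate so that only one terminus is oxidised.
- The alkoxide formed during the oxidation may trigger prototropic isomerisation of the skipped diyne to conjugated or allenic isomers.
- Fallback, one terminus at a time on a non-volatile, mono-protected diyne: it sets out from ethynylmagnesium bromide 2 and comes back to the route at 6. Copper-catalysed coupling of 2 with commercial 3-bromo-1-(trimethylsilyl)prop-1-yne (CuCl, THF) should give trimethyl(penta-1,4-diyn-1-yl)silane F5. One equivalent of n-BuLi at −78 °C gives the lithium acetylide F6, lithium tert-butylperoxide oxidises it to the lithium ynolate F7, and i-Pr3SiOTf gives triisopropyl{[5-(trimethylsilyl)penta-1,4-diyn-1-yl]oxy}silane F8. The C-silyl group is removed with K2CO3 (cat.) in methanol/THF at 0 °C, where the hindered triisopropylsilyl ether should be cleaved far more slowly than the alkynyl trimethylsilane, to give triisopropyl(penta-1,4-diyn-1-yloxy)silane F9. A second round of lithiation (lithium acetylide F10), oxidation (lithium ynolate F11) and O-silylation then gives 6.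

3. Step 7 (Fries rearrangement).
- Ipso attack of a proton or acylium ion at the very electron-rich C3 may cleave or scramble the diarylmethane bridge (retro-Friedel–Crafts).
- Chelation-assisted loss of the C6 methyl ether or premature desilylation may accompany the acyl shift.
- Fallback, avoiding Lewis acid altogether by putting the acyl group in through an aryllithium: it sets out from bis-phenol 16 and comes back to the route at 19. NBS (2 equiv, CH2Cl2, −78 °C) should brominate the only free carbon of each ring to give 2,2'-methylenebis[6-bromo-5-methoxy-4-methyl-3-(triisopropylsilyloxy)phenol] F12. Deprotonation of both phenols with n-BuLi (2 equiv) and bromine–lithium exchange with t-BuLi (4 equiv, THF, −78 °C) gives dilithium 2,2'-methylenebis[6-lithio-5-methoxy-4-methyl-3-(triisopropylsilyloxy)phenolate] F13. Acylation of F13 with N-methoxy-N-methylbutanamide (2.2 equiv, Weinreb ketone synthesis) gives 19 after aqueous work-up.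

Further compounds
F1 | step 5 | 1-(2,4,6-trihydroxy-3-methylphenyl)butan-1-one | CCCC(=O)c1c(O)cc(O)c(C)c1O
F2 | step 5 | 1-[4,6-bis(benzyloxy)-2-hydroxy-3-methylphenyl]butan-1-one | CCCC(=O)c1c(O)c(C)c(OCc2ccccc2)cc1OCc1ccccc1
F3 | step 5 | 1-[4,6-bis(benzyloxy)-2-methoxy-3-methylphenyl]butan-1-one | CCCC(=O)c1c(OC)c(C)c(OCc2ccccc2)cc1OCc1ccccc1
F4 | step 5 | 1-(4,6-dihydroxy-2-methoxy-3-methylphenyl)butan-1-one | CCCC(=O)c1c(OC)c(C)c(O)cc1O
F5 | step 2 | trimethyl(penta-1,4-diyn-1-yl)silane | C#CCC#C[Si](C)(C)C
F6 | step 2 | lithium 5-(trimethylsilyl)penta-1,4-diyn-1-ide | [Li]C#CCC#C[Si](C)(C)C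
F7 | step 2 | lithium 5-(trimethylsilyl)penta-1,4-diyn-1-olate | [Li]OC#CCC#C[Si](C)(C)C
F8 | step 2 | triisopropyl{[5-(trimethylsilyl)penta-1,4-diyn-1-yl]oxy}silane | C[Si](C)(C)C#CCC#CO[Si](C(C)C)(C(C)C)C(C)C
F9 | step 2 | triisopropyl(penta-1,4-diyn-1-yloxy)silane | C#CCC#CO[Si](C(C)C)(C(C)C)C(C)C
F10 | step 2 | lithium 5-(triisopropylsilyloxy)penta-1,4-diyn-1-ide | [Li]C#CCC#CO[Si](C(C)C)(C(C)C)C(C)C
F11 | step 2 | lithium 5-(triisopropylsilyloxy)penta-1,4-diyn-1-olate | [Li]OC#CCC#CO[Si](C(C)C)(C(C)C)C(C)C
F12 | step 7 | 2,2'-methylenebis[6-bromo-5-methoxy-4-methyl-3-(triisopropylsilyloxy)phenol] | COc1c(Br)c(O)c(Cc2c(O)c(Br)c(OC)c(C)c2O[Si](C(C)C)(C(C)C)C(C)C)c(O[Si](C(C)C)(C(C)C)C(C)C)c1C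
F13 | step 7 | dilithium 2,2'-methylenebis[6-lithio-5-methoxy-4-methyl-3-(triisopropylsilyloxy)phenolate] | COc1c([Li])c(O[Li])c(Cc2c(O[Li])c([Li])c(OC)c(C)c2O[Si](C(C)C)(C(C)C)C(C)C)c(O[Si](C(C)C)(C(C)C)C(C)C)c1C
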